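**Retrosynthetic overview**

1. Ring atoms of the cyclohexene are numbered C1 (quaternary; CH3 and the vinyl group), C2 (CH bearing the coumarin), C3=C4(CH3), C5H2, C6H2. The last disconnections are the two MOM ethers and the vinyl–coumarin bond (Suzuki coupling of an alkenylboronate, made from an ethynyl group on C1, with bromocoumarin 8).
2. Key disconnection: C3=C4 and C5–C6 together. The ring's only functional group is the C3=C4(CH3) alkene, and it borders the unfunctionalised C5H2–C6H2 edge, so C4, its methyl and C5 can be cut out as an isopropenylphosphonium salt. What remains is the open chain C3–C2–C1–C6 with CHO on C3 and CH2CO2H on C6 (oxo acid 34).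
3. The C1–C2 bond and both stereocentres come from one Ireland–Claisen rearrangement of the coumarin-3-acetate of the (S,E)-allylic alcohol 19; bromocoumarin 8 supplies both coumarin units.
4. Between Claisen and key step: CO2H → CH2OH, a δ-lactone as temporary ring, propenyl → CHO → ethynyl (a vinyl surrogate that a neighbouring radical leaves alone), then lactone opening and oxidation.
5. Order of ring formation: coumarin ring of 8 (step 2) → temporary δ-lactone (step 10, opened in step 13) → cyclohexene (step 15).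

Key step: step 15

Remark: oxo acid 34 is drawn open-chain; it is assumed to equilibrate with its cyclic 6-hydroxy-δ-lactone form and to react as the open carboxylate.
Abbreviation used in names: Cou = 8-methoxy-7-(methoxymethoxy)-2-oxo-2H-chromen-3-yl.

**Route**

Step 1
Reactants: 1 2,4-dihydroxy-3-methoxybenzaldehyde; 2 chloromethyl methyl ether
Product: 3 2-hydroxy-3-methoxy-4-(methoxymethoxy)benzaldehyde
Conditions: K2CO3, acetone, 0 °C → rt
Reagents that add atoms: chloromethyl methyl ether, COCCl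
Why: Williamson-type O-alkylation; the 4-OH is the more acidic, unhindered phenol, whereas the 2-OH is held in a hydrogen bond to the formyl group, so monoprotection at O4 is expected.

Step 2
Reactants: 3; 4 ethyl (triphenylphosphoranylidene)acetate; 5 N-bromosuccinimide
Product: 8 3-bromo-8-methoxy-7-(methoxymethoxy)-2H-chromen-2-one, via bromo ylide 6 (not isolated), via bromocinnamate 7 (not isolated)
Conditions: 4, 5, CH2Cl2, −20 °C; then 3, rt; then PhNEt2, 180 °C
Reagents that add atoms: ethyl (triphenylphosphoranylidene)acetate, CCOC(=O)C=P(c1ccccc1)(c1ccccc1)c1ccccc1; N-bromosuccinimide, O=C1CCC(=O)N1Br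
Why: Bromination of the stabilised ylide, Wittig olefination of 3 and thermal lactonisation of the o-hydroxycinnamate (E/Z equilibration at high temperature) should give the coumarin with bromine fixed at C3, because the halogen arrives on the ylide carbon.

Step 3
Reactants: 8; 9 (2-ethoxy-2-oxoethyl)zinc bromide
Product: 10 ethyl 2-Cou-acetate
Conditions: Pd2(dba)3 (cat.), XPhos, THF, 40 °C
Reagents that add atoms: (2-ethoxy-2-oxoethyl)zinc bromide, CCOC(=O)C[Zn]Br
Why: Palladium-catalysed cross-coupling of a Reformatsky reagent with an alkenyl bromide (Negishi-type ester α-arylation); oxidative addition into the C3–Br bond is fast and the neutral zinc enolate tolerates lactone and MOM acetal.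

Step 4
Reactants: 10
Product: 12 2-Cou-acetic acid, via coumarinate salt 11 (not isolated)
Conditions: LiOH, THF/H2O, rt; then 2 M HCl, 0 °C (pH 2)
Reagents that add atoms: lithium hydroxide, [Li+].[OH-]
Why: Ester saponification; hydroxide also opens the coumarin to the (Z)-coumarinate 11, which recloses on acidification because the cis-alkene holds phenol and carboxyl together, and the MOM ether should survive the short cold acidification.

Step 5
Reactants: 13 tert-butyl(but-3-yn-1-yloxy)dimethylsilane; 14 trimethylaluminium; 15 acetaldehyde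
Product: 17 rac-(3E)-6-[(tert-butyldimethylsilyl)oxy]-4-methylhex-3-en-2-ol, via alkenylalane 16 (not isolated)
Conditions: AlMe3, Cp2ZrCl2 (cat.), CH2Cl2, 0 °C → rt; then CH3CHO, −78 → 0 °C; aqueous work-up
Reagents that add atoms: trimethylaluminium, C[Al](C)C; acetaldehyde, CC=O
Why: Zirconium-catalysed syn-carboalumination of the terminal alkyne (Negishi carboalumination) places CH3 and Al cis, and the alkenylalane adds to acetaldehyde with retention, so only the (E)-trisubstituted allylic alcohol (racemic at the carbinol) should form.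

Step 6
Reactants: 17; 18 vinyl acetate
Product: 19 (2S,3E)-6-[(tert-butyldimethylsilyl)oxy]-4-methylhex-3-en-2-ol
Conditions: Novozym 435 (immobilised Candida antarctica lipase B), MTBE, 30 °C, stopped near half conversion; chromatography
Reagents that add atoms: none
Why: Lipase-catalysed kinetic resolution by transesterification; for methyl carbinols this lipase acylates the (R)-enantiomer, so the (S)-alcohol should remain and be separated from the (R)-acetate.

Step 7
Reactants: 12; 19
Product: 20 (2S,3E)-6-[(tert-butyldimethylsilyl)oxy]-4-methylhex-3-en-2-yl 2-Cou-acetate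
Conditions: DCC, DMAP (cat.), CH2Cl2, 0 °C → rt
Reagents that add atoms: none
Why: Steglich esterification; O-acylation leaves the carbinol stereocentre and the olefin geometry untouched.

Step 8
Reactants: 20
Product: 23 (2R,3R,4E)-3-{2-[(tert-butyldimethylsilyl)oxy]ethyl}-2-Cou-3-methylhex-4-enoic acid, via silyl ketene acetal 21 (not isolated), via silyl ester 22 (not isolated)
Conditions: LiHMDS, THF, −78 °C; Me3SiCl/Et3N, −78 °C → rt; PhMe, 70 °C; then aq. citric acid
Reagents that add atoms: none
Why: Ireland–Claisen rearrangement; the arylacetate-type ester should enolise to the (Z)-O-silyl ketene acetal (Cou cis to OSi), and the chair transition state with the carbinol methyl equatorial transfers the (S)-carbinol chirality to the new C1–C2 bond, which sets quaternary C1 and C2 together (Cou cis to the propenyl group, trans to CH3) and gives the (E)-propenyl group.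

Step 9
Reactants: 23
Product: 25 (2R,3R,4E)-3-(2-hydroxyethyl)-2-Cou-3-methylhex-4-en-1-ol, via silyl ether alcohol 24 (not isolated)
Conditions: BH3·SMe2, THF, 0 °C; then MeOH, CSA (cat.), rt
Reagents that add atoms: none
Why: Borane reduces the carboxylic acid faster than it adds to the hindered 1,2-disubstituted alkene or attacks the conjugated lactone, and acid-catalysed methanolysis in the same flask removes the primary TBS ether while the phenolic MOM ether should stay; no stereocentre is touched.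

Step 10
Reactants: 25
Product: 27 (4R,5R)-5-Cou-4-methyl-4-[(1E)-prop-1-en-1-yl]oxan-2-one, via lactol 26 (not isolated)
Conditions: TEMPO (cat.), PhI(OAc)2, CH2Cl2, rt
Reagents that add atoms: none
Why: Oxidative lactonisation of a 1,5-diol; the oxoammonium salt should oxidise the less hindered CH2CH2OH first, the aldehyde is trapped by the β-branched CH2OH as a lactol and oxidised on to the δ-lactone, which masks both the C3 oxygen and the future carboxyl group.

Step 11
Reactants: 27
Product: 29 (4S,5R)-5-Cou-4-methyl-2-oxooxane-4-carbaldehyde, via ozonide 28 (not isolated)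
Conditions: O3, CH2Cl2, −78 °C (indicator-dye end point); then Me2S, −78 °C → rt
Reagents that add atoms: ozone, [O-][O+]=O
Why: Ozonolysis with reductive work-up; ozone should attack the isolated electron-rich propenyl alkene well before the electron-poor coumarin C3=C4 bond, giving a non-enolisable aldehyde on the quaternary carbon.

Step 12
Reactants: 29; 30 dimethyl (1-diazo-2-oxopropyl)phosphonate
Product: 32 (4S,5R)-4-ethynyl-5-Cou-4-methyloxan-2-one, via hydroxy ester 31 (not isolated)
Conditions: 30, K2CO3, MeOH, 0 °C → rt; then PPTS (cat.), PhMe, 50 °C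
Reagents that add atoms: dimethyl (1-diazo-2-oxopropyl)phosphonate, COP(=O)(OC)C(=[N+]=[N-])C(C)=O
Why: Ohira–Bestmann (Seyferth–Gilbert) homologation turns the aldehyde into the terminal alkyne under mild carbonate conditions (the α-carbon is quaternary, so nothing can epimerise), and the δ-lactone that methanolyses under these conditions is closed again by mild acid.

Step 13
Reactants: 32
Product: 34 (3S,4R)-3-ethynyl-4-Cou-3-methyl-5-oxopentanoic acid, via ammonium carboxylate 33 (not isolated)
Conditions: Bu4NOH (1.0 equiv, aq.), THF, 0 °C; azeotropic drying; DMP, CH2Cl2, 0 °C; then 0.5 M HCl to pH 4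
Reagents that add atoms: tetrabutylammonium hydroxide, CCCC[N+](CCCC)(CCCC)CCCC.[OH-]
Why: One equivalent of hydroxide opens the reactive δ-lactone to the carboxylate salt, whose primary alcohol is oxidised directly by Dess–Martin periodinane, so the free hydroxy acid (which would relactonise) is never handled and the new aldehyde at C3 sees no strong base.

Step 14
Reactants: 35 triphenylphosphine; 36 2-bromopropene
Product: 37 triphenyl(prop-1-en-2-yl)phosphonium bromide
Conditions: Pd(PPh3)4 (cat.), PhMe, 100 °C, sealed tube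
Reagents that add atoms: none
Why: Palladium-catalysed C–P coupling of an alkenyl bromide with a triarylphosphine (oxidative addition, then reductive elimination of the phosphonium salt), the established route to alkenylphosphonium salts that direct quaternisation cannot give.

Step 15
Reactants: 34; 37
Product: 39 3-[(1R,6S)-6-ethynyl-3,6-dimethylcyclohex-2-en-1-yl]-8-methoxy-7-(methoxymethoxy)-2H-chromen-2-one, via ylide 38 (not isolated)
Conditions: Ir(dF(CF3)ppy)2(dtbbpy)PF6 (2 mol %), K2HPO4 (1.2 equiv), MeCN (0.02 M), 450 nm LEDs, 25 °C, N2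
Reagents that add atoms: triphenyl(prop-1-en-2-yl)phosphonium bromide, CC(=C)[P+](c1ccccc1)(c1ccccc1)c1ccccc1.[Br-]
Why: Proposed new method: the carboxylate of 34 is oxidised by the excited photocatalyst, CO2 is lost, and the nucleophilic primary C6 radical adds to the CH2 terminus of the electron-poor alkenylphosphonium 37 (forming C5–C6); the reduced photocatalyst then turns the α-phosphonio radical into ylide 38 (redox-neutral radical–polar crossover), which closes onto the C3 aldehyde in an intramolecular Wittig reaction (forming C3=C4) and expels Ph3PO. The closest known reaction type is the photocatalytic three-component olefination of carboxylic acids, vinylphosphonium salts and aldehydes; new here are the ring-forming Wittig terminus and the α-methyl-substituted acceptor. The six-membered ring closes by 6-exo-trig attack of the ylide carbon C4 on the aldehyde carbon C3 (oxaphosphetane, then cycloreversion), so the trisubstituted alkene is endocyclic and has no E/Z question. No stereocentre is created: C1 is quaternary and C2 is carried through from step 8. The step needs the radical to add to 37 before it rearranges, which is why C1 carries ethynyl (slow 1,2-shift) and not vinyl at this stage, and it needs C2 to keep its configuration, for which the weak heterogeneous base, high dilution and the fast six-membered Wittig closure are relied on.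

Step 16
Reactants: 39; 40 pinacolborane; 8
Product: 42 8-methoxy-3-[(E)-2-[(1R,2R)-2-Cou-1,4-dimethylcyclohex-3-en-1-yl]ethenyl]-7-(methoxymethoxy)-2H-chromen-2-one, via alkenylboronate 41 (not isolated)
Conditions: 40, Cp2Zr(H)Cl (cat.), Et3N (cat.), CH2Cl2, 40 °C; then 8, Pd(dppf)Cl2 (cat.), K3PO4, THF/H2O, 60 °C
Reagents that add atoms: 3-bromo-8-methoxy-7-(methoxymethoxy)-2H-chromen-2-one, COCOc1ccc2cc(Br)c(=O)oc2c1OC
Why: Zirconium-catalysed syn-hydroboration of the terminal alkyne gives the (E)-alkenylboronate (ring alkene and lactone are left alone), and Suzuki–Miyaura coupling with bromide 8 proceeds with retention to the (E)-alkene.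

Step 17
Reactants: 42
Product: 43 7-hydroxy-3-[(E)-2-[(1R,2R)-2-(7-hydroxy-8-methoxy-2-oxo-2H-chromen-3-yl)-1,4-dimethylcyclohex-3-en-1-yl]ethenyl]-8-methoxy-2H-chromen-2-one (CNP0264408.1)
Conditions: 3 M HCl (aq.), MeOH/THF, 40 °C
Reagents that add atoms: none
Why: Acid-catalysed acetal exchange removes both phenolic MOM ethers; the lactones, the trisubstituted ring alkene and the two stereocentres (neither acidic nor ionisable) should survive dilute acid.

**Compound list**

1 | 2,4-dihydroxy-3-methoxybenzaldehyde | O=Cc1ccc(O)c(OC)c1O | starting material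
2 | chloromethyl methyl ether | COCCl | starting material
3 | 2-hydroxy-3-methoxy-4-(methoxymethoxy)benzaldehyde | O=Cc1ccc(OCOC)c(OC)c1O | intermediate
4 | ethyl (triphenylphosphoranylidene)acetate | CCOC(=O)C=P(c1ccccc1)(c1ccccc1)c1ccccc1 | starting material
5 | N-bromosuccinimide | O=C1CCC(=O)N1Br | starting material
6 | ethyl bromo(triphenylphosphoranylidene)acetate | CCOC(=O)C(Br)=P(c1ccccc1)(c1ccccc1)c1ccccc1 | intermediate
7 | ethyl (2E)-2-bromo-3-[2-hydroxy-3-methoxy-4-(methoxymethoxy)phenyl]prop-2-enoate | CCOC(=O)/C(Br)=C\c1ccc(OCOC)c(OC)c1O | intermediate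
8 | 3-bromo-8-methoxy-7-(methoxymethoxy)-2H-chromen-2-one | COCOc1ccc2cc(Br)c(=O)oc2c1OC | intermediate
9 | (2-ethoxy-2-oxoethyl)zinc bromide | CCOC(=O)C[Zn]Br | starting material
10 | ethyl 2-Cou-acetate | CCOC(=O)Cc1cc2ccc(OCOC)c(OC)c2oc1=O | intermediate
11 | trilithium (2Z)-2-{[3-methoxy-4-(methoxymethoxy)-2-oxidophenyl]methylidene}butanedioate | [Li+].[Li+].[Li+].[O-]C(=O)C/C(C([O-])=O)=C/c1ccc(OCOC)c(OC)c1[O-] | intermediate
12 | 2-Cou-acetic acid | OC(=O)Cc1cc2ccc(OCOC)c(OC)c2oc1=O | intermediate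
13 | tert-butyl(but-3-yn-1-yloxy)dimethylsilane | C#CCCO[Si](C)(C)C(C)(C)C | starting material
14 | trimethylaluminium | C[Al](C)C | starting material
15 | acetaldehyde | CC=O | starting material
16 | {(1E)-4-[(tert-butyldimethylsilyl)oxy]-2-methylbut-1-en-1-yl}dimethylalane | C[Al](C)/C=C(\C)CCO[Si](C)(C)C(C)(C)C | intermediate
17 | rac-(3E)-6-[(tert-butyldimethylsilyl)oxy]-4-methylhex-3-en-2-ol | CC(O)/C=C(\C)CCO[Si](C)(C)C(C)(C)C | intermediate
18 | vinyl acetate | CC(=O)OC=C | starting material
19 | (2S,3E)-6-[(tert-butyldimethylsilyl)oxy]-4-methylhex-3-en-2-ol | C[C@H](O)/C=C(\C)CCO[Si](C)(C)C(C)(C)C | intermediate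
20 | (2S,3E)-6-[(tert-butyldimethylsilyl)oxy]-4-methylhex-3-en-2-yl 2-Cou-acetate | C[C@H](OC(=O)Cc1cc2ccc(OCOC)c(OC)c2oc1=O)/C=C(\C)CCO[Si](C)(C)C(C)(C)C | intermediate
21 | (Z)-O-trimethylsilyl ketene acetal of 20 (Cou cis to OSiMe3) | C[C@H](O/C(O[Si](C)(C)C)=C/c1cc2ccc(OCOC)c(OC)c2oc1=O)/C=C(\C)CCO[Si](C)(C)C(C)(C)C | intermediate
22 | trimethylsilyl (2R,3R,4E)-3-{2-[(tert-butyldimethylsilyl)oxy]ethyl}-2-Cou-3-methylhex-4-enoate | C/C=C/[C@@]([C@@H](C(=O)O[Si](C)(C)C)c1cc2ccc(OCOC)c(OC)c2oc1=O)(C)CCO[Si](C)(C)C(C)(C)C | intermediate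
23 | (2R,3R,4E)-3-{2-[(tert-butyldimethylsilyl)oxy]ethyl}-2-Cou-3-methylhex-4-enoic acid | C/C=C/[C@@]([C@@H](C(=O)O)c1cc2ccc(OCOC)c(OC)c2oc1=O)(C)CCO[Si](C)(C)C(C)(C)C | intermediate
24 | (2R,3R,4E)-3-{2-[(tert-butyldimethylsilyl)oxy]ethyl}-2-Cou-3-methylhex-4-en-1-ol | C/C=C/[C@@]([C@@H](CO)c1cc2ccc(OCOC)c(OC)c2oc1=O)(C)CCO[Si](C)(C)C(C)(C)C | intermediate
25 | (2R,3R,4E)-3-(2-hydroxyethyl)-2-Cou-3-methylhex-4-en-1-ol | C/C=C/[C@@]([C@@H](CO)c1cc2ccc(OCOC)c(OC)c2oc1=O)(C)CCO | intermediate
26 | (4R,5R)-5-Cou-4-methyl-4-[(1E)-prop-1-en-1-yl]oxan-2-ol (both anomers) | C/C=C/[C@@]1(C)CC(O)OC[C@H]1c1cc2ccc(OCOC)c(OC)c2oc1=O | intermediate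
27 | (4R,5R)-5-Cou-4-methyl-4-[(1E)-prop-1-en-1-yl]oxan-2-one | C/C=C/[C@@]1(C)CC(=O)OC[C@H]1c1cc2ccc(OCOC)c(OC)c2oc1=O | intermediate
28 | secondary ozonide of 27: (4S,5R)-5-Cou-4-methyl-4-(5-methyl-1,2,4-trioxolan-3-yl)oxan-2-one | CC1OOC(O1)[C@@]2(C)CC(=O)OC[C@H]2c2cc3ccc(OCOC)c(OC)c3oc2=O | intermediate
29 | (4S,5R)-5-Cou-4-methyl-2-oxooxane-4-carbaldehyde | O=C[C@@]1(C)CC(=O)OC[C@H]1c1cc2ccc(OCOC)c(OC)c2oc1=O | intermediate
30 | dimethyl (1-diazo-2-oxopropyl)phosphonate | COP(=O)(OC)C(=[N+]=[N-])C(C)=O | starting material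
31 | methyl (3S,4R)-3-ethynyl-5-hydroxy-4-Cou-3-methylpentanoate | C#C[C@@]([C@@H](CO)c1cc2ccc(OCOC)c(OC)c2oc1=O)(C)CC(=O)OC | intermediate
32 | (4S,5R)-4-ethynyl-5-Cou-4-methyloxan-2-one | C#C[C@@]1(C)CC(=O)OC[C@H]1c1cc2ccc(OCOC)c(OC)c2oc1=O | intermediate
33 | tetrabutylammonium (3S,4R)-3-ethynyl-5-hydroxy-4-Cou-3-methylpentanoate | C#C[C@@]([C@@H](CO)c1cc2ccc(OCOC)c(OC)c2oc1=O)(C)CC(=O)[O-].CCCC[N+](CCCC)(CCCC)CCCC | intermediate
34 | (3S,4R)-3-ethynyl-4-Cou-3-methyl-5-oxopentanoic acid | C#C[C@@]([C@@H](C=O)c1cc2ccc(OCOC)c(OC)c2oc1=O)(C)CC(=O)O | intermediate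
35 | triphenylphosphine | c1ccc(cc1)P(c1ccccc1)c1ccccc1 | starting material
36 | 2-bromopropene | CC(Br)=C | starting material
37 | triphenyl(prop-1-en-2-yl)phosphonium bromide | CC(=C)[P+](c1ccccc1)(c1ccccc1)c1ccccc1.[Br-] | intermediate
38 | ylide: (3S,4R)-3-ethynyl-4-Cou-3-methyl-5-oxo-1-[2-(triphenylphosphoranylidene)propyl]pentane skeleton (C6H2–C5H2–C4(CH3)=PPh3) | C#C[C@@]([C@@H](C=O)c1cc2ccc(OCOC)c(OC)c2oc1=O)(C)CCC(C)=P(c1ccccc1)(c1ccccc1)c1ccccc1 | intermediate
39 | 3-[(1R,6S)-6-ethynyl-3,6-dimethylcyclohex-2-en-1-yl]-8-methoxy-7-(methoxymethoxy)-2H-chromen-2-one | C#C[C@@]1(C)CCC(C)=C[C@H]1c1cc2ccc(OCOC)c(OC)c2oc1=O | intermediate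
40 | pinacolborane | [H]B1OC(C)(C)C(C)(C)O1 | starting material
41 | 3-[(1R,6R)-3,6-dimethyl-6-[(E)-2-(4,4,5,5-tetramethyl-1,3,2-dioxaborolan-2-yl)ethenyl]cyclohex-2-en-1-yl]-8-methoxy-7-(methoxymethoxy)-2H-chromen-2-one | CC1(C)OB(/C=C/[C@@]2(C)CCC(C)=C[C@H]2c2cc3ccc(OCOC)c(OC)c3oc2=O)OC1(C)C | intermediate
42 | 8-methoxy-3-[(E)-2-[(1R,2R)-2-Cou-1,4-dimethylcyclohex-3-en-1-yl]ethenyl]-7-(methoxymethoxy)-2H-chromen-2-one | COCOc1ccc2cc(/C=C/[C@@]3(C)CCC(C)=C[C@H]3c3cc4ccc(OCOC)c(OC)c4oc3=O)c(=O)oc2c1OC | intermediate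
43 | 7-hydroxy-3-[(E)-2-[(1R,2R)-2-(7-hydroxy-8-methoxy-2-oxo-2H-chromen-3-yl)-1,4-dimethylcyclohex-3-en-1-yl]ethenyl]-8-methoxy-2H-chromen-2-one | COc1c(O)ccc2cc(/C=C/[C@@]3(C)CCC(C)=C[C@H]3c3cc4ccc(O)c(OC)c4oc3=O)c(=O)oc12 | target

**Step count and risks**

Total step count: 17. Longest linear sequence: 14 steps (1, 2, 3, 4, 7, 8, 9, 10, 11, 12, 13, 15, 16, 17, from aldehyde 1).

Steps most likely to fail:

Step 15 (Proposed new method). The ylide may be quenched by proton transfer from the acidic α-coumarinyl aldehyde, which would also erode the C2 configuration; the carboxylate may add reversibly to the phosphonium salt instead of being oxidised; or the radical may be lost by hydrogen abstraction. The fallback uses known reactions only, sets out from 34 and comes back at 42. Methylenation of the aldehyde of 34 (Zn, CH2Br2, TiCl4) should give (3S,4R)-3-ethynyl-4-Cou-3-methylhex-5-enoic acid F1. Photocatalytic decarboxylative allylation of F1 with 2-methylallyl phenyl sulfone (same iridium photocatalyst, K2HPO4) then forms the C5–C6 bond and gives 3-[(3R,4S)-4-ethynyl-4,6-dimethylhepta-1,6-dien-3-yl]-8-methoxy-7-(methoxymethoxy)-2H-chromen-2-one F2. Hydroboration of the alkyne to the alkenylboronate F3 (not isolated) and Suzuki coupling with 8, as in step 16, give the triene F4. Ring-closing metathesis of F4 (second-generation Hoveyda–Grubbs catalyst, PhMe, 80 °C) closes C3=C4 and gives 42. The Suzuki coupling is placed before the metathesis so that no alkyne meets the ruthenium carbene.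

Step 13. Hydroxide may open the coumarin lactone in competition with the δ-lactone, the hydroxy acid may relactonise before it is oxidised, and the carboxylate may epimerise C2 once the aldehyde is present. The fallback sets out from 32 and comes back at 34, replacing the salt oxidation by an ester that is cleaved under neutral conditions. Transesterification of 32 in allyl alcohol (K2CO3 cat., neutralised before concentration) should give prop-2-en-1-yl (3S,4R)-3-ethynyl-5-hydroxy-4-Cou-3-methylpentanoate F5. Dess–Martin oxidation gives prop-2-en-1-yl (3S,4R)-3-ethynyl-4-Cou-3-methyl-5-oxopentanoate F6. Deallylation with Pd(PPh3)4 and PhSiH3 in CH2Cl2 then releases 34.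

Step 10. Oxidation may start at the wrong hydroxyl (the CH2OH on C2), which would give the regioisomeric lactone with the carbonyl at C3. The fallback fixes the regiochemistry by protecting groups, sets out from 24 (isolated by leaving out the acid methanolysis of step 9) and comes back at 27. Acetylation (Ac2O, pyridine) gives (2R,3R,4E)-3-{2-[(tert-butyldimethylsilyl)oxy]ethyl}-2-Cou-3-methylhex-4-en-1-yl acetate F7. Desilylation (CSA, MeOH) gives (2R,3R,4E)-3-(2-hydroxyethyl)-2-Cou-3-methylhex-4-en-1-yl acetate F8. Oxidation with TEMPO/PhI(OAc)2 in aqueous MeCN gives (3R,4E)-3-[(1R)-2-(acetyloxy)-1-Cou-ethyl]-3-methylhex-4-enoic acid F9. Methanolysis of the acetate (K2CO3, MeOH) followed by acidification lets the hydroxy acid close to 27.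

Further compounds
F1 | step 15 | (3S,4R)-3-ethynyl-4-Cou-3-methylhex-5-enoic acid | C#C[C@@]([C@@H](C=C)c1cc2ccc(OCOC)c(OC)c2oc1=O)(C)CC(=O)O
F2 | step 15 | 3-[(3R,4S)-4-ethynyl-4,6-dimethylhepta-1,6-dien-3-yl]-8-methoxy-7-(methoxymethoxy)-2H-chromen-2-one | C#C[C@@]([C@@H](C=C)c1cc2ccc(OCOC)c(OC)c2oc1=O)(C)CCC(C)=C
F3 | step 15 | 3-[(3R,4R)-4,6-dimethyl-4-[(E)-2-(4,4,5,5-tetramethyl-1,3,2-dioxaborolan-2-yl)ethenyl]hepta-1,6-dien-3-yl]-8-methoxy-7-(methoxymethoxy)-2H-chromen-2-one | CC1(C)OB(/C=C/[C@@]([C@@H](C=C)c2cc3ccc(OCOC)c(OC)c3oc2=O)(C)CCC(C)=C)OC1(C)C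
F4 | step 15 | 8-methoxy-3-[(1E,3R,4R)-4-Cou-3-methyl-3-(3-methylbut-3-en-1-yl)hexa-1,5-dien-1-yl]-7-(methoxymethoxy)-2H-chromen-2-one | COCOc1ccc2cc(/C=C/[C@@]([C@@H](C=C)c3cc4ccc(OCOC)c(OC)c4oc3=O)(C)CCC(C)=C)c(=O)oc2c1OC
F5 | step 13 | prop-2-en-1-yl (3S,4R)-3-ethynyl-5-hydroxy-4-Cou-3-methylpentanoate | C#C[C@@]([C@@H](CO)c1cc2ccc(OCOC)c(OC)c2oc1=O)(C)CC(=O)OCC=C
F6 | step 13 | prop-2-en-1-yl (3S,4R)-3-ethynyl-4-Cou-3-methyl-5-oxopentanoate | C#C[C@@]([C@@H](C=O)c1cc2ccc(OCOC)c(OC)c2oc1=O)(C)CC(=O)OCC=C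
F7 | step 10 | (2R,3R,4E)-3-{2-[(tert-butyldimethylsilyl)oxy]ethyl}-2-Cou-3-methylhex-4-en-1-yl acetate | C/C=C/[C@@]([C@@H](COC(C)=O)c1cc2ccc(OCOC)c(OC)c2oc1=O)(C)CCO[Si](C)(C)C(C)(C)C
F8 | step 10 | (2R,3R,4E)-3-(2-hydroxyethyl)-2-Cou-3-methylhex-4-en-1-yl acetate | C/C=C/[C@@]([C@@H](COC(C)=O)c1cc2ccc(OCOC)c(OC)c2oc1=O)(C)CCO
F9 | step 10 | (3R,4E)-3-[(1R)-2-(acetyloxy)-1-Cou-ethyl]-3-methylhex-4-enoic acid | C/C=C/[C@@]([C@@H](COC(C)=O)c1cc2ccc(OCOC)c(OC)c2oc1=O)(C)CC(=O)O
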